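**Retrosynthetic overview**

- A retro-[4+2] opens the ring C(Me) bridgehead–C(=O)–C(OH)Me–CH bridgehead–CH2–C(spiro) at both bonds to the CH2–C(spiro) bridge. This gives (R)-sorbicillinol as diene and a cyclohexene-fused 3-methylidene-1,4-dioxan-2-one as dienophile, and copies the presumed biosynthesis.
- Enabling feature: the bridge C(=O)–C(=C(OH)sorbyl) is the enolised pair of central carbons of a cyclohexa-2,4-dienone, so the quinol carbocycle is a masked diene. The spiro carbon carrying O and C=O next to a CH2 is the retron of an exocyclic captodative alkene.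
- Diene: 2,4-dimethylresorcinol + sorbic acid → sorbicillin → Wessely acetoxylation → resolved (R)-quinol acetate, unmasked in the flask.
- Dienophile: (−)-shikimic acid keeps C4 and C5 and is inverted at C3 (Mitsunobu); then Rh-carbenoid O–H insertion, lactonisation onto O4 and Horner–Wadsworth–Emmons methylenation.
- Ring order: cyclohexene (chiral pool) → dioxanone (step 5); arene → cyclohexadienone (step 8); bicyclo[2.2.2]octane last (step 10).

Key step: step 10

Remark: read from the SMILES, the quinol carbinol carbon is (R) and the cyclohexene carbons are those of 3-epi-shikimate ((3S,4S,5R), all-trans); both are therefore fixed by chemical means whose sense can be chosen (resolution; inversion of natural shikimate at C3).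

Numbering used: shikimate numbering (C1 bears the ester, C3 is allylic); sorbicillin numbering (C1 bears the sorbyl ketone, C2 OH, C3 Me, C4 O, C5 the carbinol carbon, C6 H).

**Route**

Step 1
Reactants: 1 (−)-shikimic acid
Product: 3 methyl 4,5-O-(2,3-dimethoxybutane-2,3-diyl)shikimate (3-OH free), via methyl shikimate 2 (not isolated)
Conditions: butane-2,3-dione, HC(OMe)3, MeOH, CSA (cat.), reflux
Reagents that add atoms: methanol, CO; butane-2,3-dione, CC(=O)C(C)=O; trimethyl orthoformate (methoxy source and water scavenger), COC(OC)OC
Why: Fischer esterification and thermodynamically controlled butane-2,3-diacetal formation select the trans-diequatorial 4,5-diol (both OMe axial, anomeric stabilisation), leave the axial allylic 3-OH free and touch no ring stereocentre.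

Step 2
Reactants: 3 methyl 4,5-O-(2,3-dimethoxybutane-2,3-diyl)shikimate
Product: 4 methyl 3-epi-3-O-(4-nitrobenzoyl)-4,5-O-(2,3-dimethoxybutane-2,3-diyl)shikimate
Conditions: 4-nitrobenzoic acid, PPh3, DIAD, THF, 0 °C to rt
Reagents that add atoms: 4-nitrobenzoic acid, O=C(O)c1ccc(cc1)[N+](=O)[O-]
Why: Mitsunobu reaction, in which SN2 displacement of the axial allylic oxyphosphonium inverts C3 to the (3S), all-trans series, while SN2′ attack is disfavoured because it would have to occur at the ester-bearing C1.

Step 3
Reactants: 4 methyl 3-epi-3-O-(4-nitrobenzoyl)-4,5-O-(2,3-dimethoxybutane-2,3-diyl)shikimate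
Product: 5 methyl 3-epi-4,5-O-(2,3-dimethoxybutane-2,3-diyl)shikimate
Conditions: K2CO3 (cat.), MeOH, 0 °C
Reagents that add atoms: none
Why: Base-catalysed transesterification (methanolysis) removes the activated aryl ester by acyl–oxygen cleavage, so C3 keeps its new configuration, the C1 methyl ester is degenerate in methanol and the diacetal is base-stable.

Step 4
Reactants: 5 methyl 3-epi-4,5-O-(2,3-dimethoxybutane-2,3-diyl)shikimate
Product: 6 methyl 3-epi-3-O-[(diethoxyphosphoryl)(ethoxycarbonyl)methyl]-4,5-O-(2,3-dimethoxybutane-2,3-diyl)shikimate (both epimers at the P-bearing carbon)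
Conditions: ethyl diazo(diethoxyphosphoryl)acetate, Rh2(OAc)4 (2 mol %), benzene, 80 °C
Reagents that add atoms: ethyl 2-diazo-2-(diethoxyphosphoryl)acetate, CCOC(=O)C(=[N+]=[N-])P(=O)(OCC)OCC
Why: Rhodium-carbenoid O–H insertion, the established entry to enolpyruvyl ethers of shikimate-type alcohols, should form the C3–O–C bond with retention at C3 because the electron-poor enoate resists cyclopropanation; the new centre is an inconsequential epimer mixture that becomes sp2 in step 6.

Step 5
Reactants: 6 methyl 3-epi-3-O-[(diethoxyphosphoryl)(ethoxycarbonyl)methyl]-4,5-O-(2,3-dimethoxybutane-2,3-diyl)shikimate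
Product: 8 phosphono-dioxanone (trans-fused 3-(diethoxyphosphoryl)-1,4-dioxan-2-one on O3/O4 of methyl 3-epi-shikimate with 5-OH free), via diol 7 (not isolated)
Conditions: TFA/H2O (9:1), 0 °C to rt; evaporate; then p-TsOH·H2O (cat.), toluene, 70 °C
Reagents that add atoms: none
Why: Acidic acetal hydrolysis frees the trans-4,5-diol and acid-catalysed lactonisation (intramolecular transesterification) closes the trans-fused six-membered dioxanone onto O4, the alternative through O5 being a strained bridged seven-membered ring.

Step 6
Reactants: 8 phosphono-dioxanone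
Product: 9 methylidene-dioxanone dienophile (methyl 3-epi-shikimate 3-O-(1-carboxyvinyl) ether 4-lactone, (3S,4S,5R))
Conditions: 37% aq. CH2O, K2CO3, THF, 0 °C
Reagents that add atoms: formaldehyde, C=O
Why: Horner–Wadsworth–Emmons olefination with formaldehyde, the standard route from α-phosphono lactones to α-methylene lactones, should work here because the α-alkoxy phosphonate is acidic enough for carbonate base, which spares the lactone, the free 5-OH and the enoate.

Step 7
Reactants: 10 2,4-dimethylresorcinol; 11 sorbic acid
Product: 12 sorbicillin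
Conditions: BF3·OEt2, 90 °C
Reagents that add atoms: none
Why: Friedel–Crafts acylation promoted by BF3 occurs at the only ring position that is ortho to one hydroxyl and para to the other, and the resulting chelated 2-hydroxyaryl ketone is protected from over-reaction.

Step 8
Reactants: 12 sorbicillin
Product: 13 rac-sorbicillinol acetate (5-acetoxy o-quinol acetate)
Conditions: Pb(OAc)4, AcOH/CH2Cl2, 0 °C to rt
Reagents that add atoms: lead tetraacetate, CC(=O)O[Pb](OC(C)=O)(OC(C)=O)OC(C)=O
Why: Wessely acetoxylation (oxidative dearomatisation by tetravalent lead bound at the free 4-OH, the 2-OH being tied up in the hydrogen bond to the ketone) delivers acetate to the methyl-bearing ortho carbon C5 as a racemate, the minor C3 regioisomer being removed by chromatography.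

Step 9
Reactants: 13 rac-sorbicillinol acetate
Product: 14 (R)-sorbicillinol acetate
Conditions: preparative HPLC, amylose tris(3,5-dimethylphenylcarbamate) stationary phase, hexane/i-PrOH, 0.1% TFA
Reagents that add atoms: none
Why: Chromatographic resolution of enantiomers is reliable here because the quaternary acetoxy centre has no racemisation pathway; the (R) antipode is to be assigned by ECD or X-ray analysis and the (S) antipode can be returned to 12 by Zn/AcOH reduction.

Step 10
Reactants: 14 (R)-sorbicillinol acetate (2 equiv); 9 methylidene-dioxanone dienophile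
Product: 16 target CNP0259039.2, via (R)-sorbicillinol 15 (not isolated)
Conditions: a) 14, KOH, THF/H2O (9:1), 0 °C; b) 1 M HCl to pH 6–7; c) slow addition to 9 in THF/pH 7 phosphate buffer, 20 °C, dark; reversed-phase HPLC
Reagents that add atoms: none
Why: Saponification of the tertiary acetate gives the quinolate of 15, and neutralisation frees the cyclohexa-2,4-dienone whose carbons C3(Me)=C2(OH)–C1(acyl)=C6H act as a push–pull diene toward the captodative exocyclic alkene of 9 in a concerted, asynchronous intermolecular Diels–Alder reaction, the primary adduct being the enol tautomer of 16. The closest known reaction type is the biomimetic Diels–Alder chemistry of sorbicillinol itself, which dimerises through this diene and adds vinyl ethers and styrenes across it. Two six-membered rings of the bicyclo[2.2.2]octane close at once by suprafacial addition of both alkene termini to C3 and C6 on one diene face, and the spiro junction arises because the dienophile double bond is exocyclic to the dioxanone. The two bridgeheads are controlled by C5 of 15 (attack syn to the C5 hydroxyl and anti to the C5 methyl, the usual facial preference of o-quinols), and the spiro carbon by the Alder endo rule (lactone carbonyl under C1–C2 of the diene, ether oxygen exo), the shikimate-derived centres being spectators. Regioselectivity should follow from matched polarisation (CH2 terminus of the alkoxyacrylate to the electrophilic C6, alkoxy-bearing carbon to the enol-activated C3); the exo spiro epimer is the expected separable minor product, and second-order dimerisation of 15 is held back by adding it slowly to concentrated 9.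

**Compound list**

1 | (−)-shikimic acid, (3R,4S,5R)-3,4,5-trihydroxycyclohex-1-ene-1-carboxylic acid | O[C@@H]1C=C(C(=O)O)C[C@@H](O)[C@@H]1O | starting material
2 | methyl shikimate | O[C@@H]1C=C(C(=O)OC)C[C@@H](O)[C@@H]1O | intermediate
3 | methyl 4,5-O-(2,3-dimethoxybutane-2,3-diyl)shikimate (trans-fused diacetal, both OMe axial, 3-OH free) | COC(=O)C1=C[C@@H](O)[C@H]2O[C@](C)(OC)[C@@](C)(OC)O[C@@H]2C1 | intermediate
4 | methyl 3-epi-3-O-(4-nitrobenzoyl)-4,5-O-(2,3-dimethoxybutane-2,3-diyl)shikimate | COC(=O)C1=C[C@H](OC(=O)c3ccc(cc3)[N+](=O)[O-])[C@H]2O[C@](C)(OC)[C@@](C)(OC)O[C@@H]2C1 | intermediate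
5 | methyl 3-epi-4,5-O-(2,3-dimethoxybutane-2,3-diyl)shikimate ((3S) carbinol, all-trans) | COC(=O)C1=C[C@H](O)[C@H]2O[C@](C)(OC)[C@@](C)(OC)O[C@@H]2C1 | intermediate
6 | methyl 3-epi-3-O-[(diethoxyphosphoryl)(ethoxycarbonyl)methyl]-4,5-O-(2,3-dimethoxybutane-2,3-diyl)shikimate (both epimers at the P-bearing carbon) | COC(=O)C1=C[C@H](OC(C(=O)OCC)P(=O)(OCC)OCC)[C@H]2O[C@](C)(OC)[C@@](C)(OC)O[C@@H]2C1 | intermediate
7 | methyl 3-epi-3-O-[(diethoxyphosphoryl)(ethoxycarbonyl)methyl]shikimate (4,5-diol) | COC(=O)C1=C[C@H](OC(C(=O)OCC)P(=O)(OCC)OCC)[C@@H](O)[C@H](O)C1 | intermediate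
8 | phosphono-dioxanone: methyl 3-epi-shikimate with O3 and O4 bridged by CH[P(O)(OEt)2]–C(=O) (carbonyl on O4, trans-fused, 5-OH free) | COC(=O)C1=C[C@@H]2OC(P(=O)(OCC)OCC)C(=O)O[C@H]2[C@H](O)C1 | intermediate
9 | methylidene-dioxanone dienophile: methyl 3-epi-shikimate 3-O-(1-carboxyvinyl) ether 4-lactone, (3S,4S,5R) | COC(=O)C1=C[C@@H]2OC(=C)C(=O)O[C@H]2[C@H](O)C1 | intermediate
10 | 2,4-dimethylresorcinol (2,4-dimethylbenzene-1,3-diol) | Cc1ccc(O)c(C)c1O | starting material
11 | sorbic acid, (2E,4E)-hexa-2,4-dienoic acid | C/C=C/C=C/C(=O)O | starting material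
12 | sorbicillin, (2E,4E)-1-(2,4-dihydroxy-3,5-dimethylphenyl)hexa-2,4-dien-1-one | C/C=C/C=C/C(=O)c1cc(C)c(O)c(C)c1O | intermediate
13 | rac-sorbicillinol acetate (racemic 5-acetoxy o-quinol acetate of sorbicillin) | C/C=C/C=C/C(=O)C1=CC(C)(OC(C)=O)C(=O)C(C)=C1O | intermediate
14 | (R)-sorbicillinol acetate | C/C=C/C=C/C(=O)C1=C[C@@](C)(OC(C)=O)C(=O)C(C)=C1O | intermediate
15 | (R)-sorbicillinol | C/C=C/C=C/C(=O)C1=C[C@@](C)(O)C(=O)C(C)=C1O | intermediate
16 | target CNP0259039.2 (endo adduct: lactone carbonyl syn to the enolised diketone bridge, quinol OH syn to the CH2 of the new bridge) | C/C=C/C=C/C(O)=C1/C(=O)[C@@]2(C)C(=O)[C@](C)(O)[C@@H]1C[C@]21O[C@H]2C=C(C(=O)OC)C[C@@H](O)[C@@H]2OC1=O | target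

**Summary**

Total step count: 10. Longest linear sequence: 7 steps (steps 1–6 and 10, from (−)-shikimic acid); the diene branch is steps 7–9.

**Steps most likely to fail, with fallbacks**

1. Step 10. The free quinol may dimerise faster than it adds to 9, the dioxanone may hydrolyse in the aqueous medium, and endo/exo selectivity may be low. The fallback sets out from 14 and 9 and uses the acetate itself as the diene, which cannot dimerise readily. Thermal Diels–Alder reaction of 14 with 9 (toluene, 70 °C) should give the O-acetyl adduct F1, with attack syn to the acetoxy group as is usual for o-quinol acetates. Methanolysis (K2CO3, MeOH, 0 °C) then removes the unhindered acetyl group, while the lactone carbonyl is shielded by the fully substituted spiro carbon. The fallback comes back to the route at 16.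

2. Step 6. The base may open the dioxanone, cause β-elimination of the lactone oxygen from C4 after vinylogous deprotonation at C3, or trigger oxa-Michael addition of the 5-OH to the new acrylate. The fallback sets out from 6 and olefinates before the ring and the free hydroxyl exist. Horner–Wadsworth–Emmons reaction of 6 with formaldehyde (K2CO3, aq. CH2O, THF) should give the diacetal-protected enolpyruvate F2. TFA/H2O then frees the diol enolpyruvate F3, and acid-catalysed lactonisation (p-TsOH, toluene, 70 °C) closes the dioxanone. The fallback comes back to the route at 9.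

3. Step 9. Separation of the enantiomers may be incomplete, or the acidic enol may tail or degrade on the column. The fallback sets out from 13 (with 9) and resolves through the cycloaddition instead. Racemic 13 is unmasked by the KOH/HCl protocol of step 10 to racemic sorbicillinol F4, which is added to enantiopure 9. The two endo adducts, 16 and the diastereomeric adduct F5 (mirror-image bicyclic core on the same dioxanone), are diastereomers and should be separable by ordinary reversed-phase HPLC. The fallback comes back to the route at 16.

**Further compounds**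

F1 | step 10 | O-acetyl adduct (acetate of 16 at the quinol oxygen) | C/C=C/C=C/C(O)=C1/C(=O)[C@@]2(C)C(=O)[C@](C)(OC(C)=O)[C@@H]1C[C@]21O[C@H]2C=C(C(=O)OC)C[C@@H](O)[C@@H]2OC1=O
F2 | step 6 | methyl 3-epi-3-O-[1-(ethoxycarbonyl)vinyl]-4,5-O-(2,3-dimethoxybutane-2,3-diyl)shikimate | COC(=O)C1=C[C@H](OC(=C)C(=O)OCC)[C@H]2O[C@](C)(OC)[C@@](C)(OC)O[C@@H]2C1
F3 | step 6 | methyl 3-epi-3-O-[1-(ethoxycarbonyl)vinyl]shikimate (4,5-diol) | COC(=O)C1=C[C@H](OC(=C)C(=O)OCC)[C@@H](O)[C@H](O)C1
F4 | step 9 | rac-sorbicillinol | C/C=C/C=C/C(=O)C1=CC(C)(O)C(=O)C(C)=C1O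
F5 | step 9 | diastereomeric endo adduct from (S)-sorbicillinol and 9 | C/C=C/C=C/C(O)=C1/C(=O)[C@]2(C)C(=O)[C@@](C)(O)[C@H]1C[C@@]21O[C@H]2C=C(C(=O)OC)C[C@@H](O)[C@@H]2OC1=O
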